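The ten-membered carbocycle is not made by C–C macrocyclisation. Its Z-trisubstituted C1=C10 alkene is read as a C1 methylene and a C10 methyl-bearing methine bridged by sulfur, so the ring is first closed as an eleven-membered thiacycle by thiolate alkylation at C1. A Ramberg–Bäcklund reaction of the derived C1–SO2–C10 sulfone then forms C1=C10 and contracts the ring to the germacrane skeleton in one operation. The sulfone carries TBS ethers at C3 and C9 and the butenolide masked as a C6/C12 dioxepine with a C13 PMB ether; its tetrasubstituted C7=C11 alkene comes from olefination of a symmetric dioxanone, C6 from a CBS reduction.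

Key step: step 23

Remark: germacrane numbering is used throughout (ring C1–C10, C11–C13 on the lactone, C14 on C10, C15 on C4); C10 is (R) as carbinol and (S) once it carries sulfur, and because step 23 erases this centre the minor C10 epimer from step 8 is carried along.

Step 1
Reactants: 1 3-chloropropanoyl chloride; 2 bis(trimethylsilyl)acetylene
Product: 3 5-chloro-1-(trimethylsilyl)pent-1-yn-3-one
Conditions: AlCl3, CH2Cl2, 0 °C
Reagents that add atoms: none
Why: Friedel–Crafts-type ipso-acylation of an alkynylsilane should exchange only one silyl group because the ynone formed is deactivated towards a second acylation.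

Step 2
Reactants: 3 5-chloro-1-(trimethylsilyl)pent-1-yn-3-one
Product: 4 (S)-5-chloro-1-(trimethylsilyl)pent-1-yn-3-ol
Conditions: Ru[(S,S)-TsDPEN](p-cymene) (1 mol %), i-PrOH, rt
Reagents that add atoms: none
Why: Noyori asymmetric transfer hydrogenation of an alkynyl ketone, in which the (S,S)-catalyst is expected to give the (S)-carbinol at C3 by reagent control while the base-free medium spares the β-chloro ketone.

Step 3
Reactants: 4 (S)-5-chloro-1-(trimethylsilyl)pent-1-yn-3-ol
Product: 5 (S)-3-(tert-butyldimethylsilyloxy)-5-chloro-1-(trimethylsilyl)pent-1-yne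
Conditions: TBSCl, imidazole, DMF, rt
Reagents that add atoms: tert-butyldimethylsilyl chloride CC(C)(C)[Si](C)(C)Cl
Why: Standard imidazole-promoted silylation of a secondary propargylic alcohol; the TBS ether must last until step 24.

Step 4
Reactants: 5 (S)-3-(tert-butyldimethylsilyloxy)-5-chloro-1-(trimethylsilyl)pent-1-yne
Product: 6 (S)-3-(tert-butyldimethylsilyloxy)-5-chloropent-1-yne (C1–C5 unit: C1–Cl, C3–OTBS, C4≡C5)
Conditions: K2CO3 (0.2 equiv), MeOH, rt
Reagents that add atoms: none
Why: Methoxide-catalysed protodesilylation cleaves only the C(sp)–SiMe3 bond, the O–TBS ether and the primary chloride being inert at room temperature.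

Step 5
Reactants: 7 tris(hydroxymethyl)aminomethane hydrochloride; 8 4-methoxybenzaldehyde dimethyl acetal
Product: 9 [5-amino-2-(4-methoxyphenyl)-1,3-dioxan-5-yl]methanol
Conditions: p-TsOH·H2O (cat.), DMF, rt; then Et3N
Reagents that add atoms: none
Why: Acid-catalysed transacetalisation closes the six-membered 1,3-dioxane over two of the three hydroxymethyl arms of the amino triol.

Step 6
Reactants: 9 [5-amino-2-(4-methoxyphenyl)-1,3-dioxan-5-yl]methanol
Product: 10 2-(4-methoxyphenyl)-1,3-dioxan-5-one
Conditions: NaIO4, KH2PO4, H2O, 0 °C to rt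
Reagents that add atoms: water O
Why: Periodate cleavage of the 1,2-amino alcohol (Malaprade-type) gives the imine, which water hydrolyses to the symmetric ketone.

Step 7
Reactants: 11 (S)-5-(hydroxymethyl)dihydrofuran-2(3H)-one
Product: 12 (S)-5-oxotetrahydrofuran-2-carbaldehyde
Conditions: (COCl)2, DMSO, CH2Cl2, −78 °C; Et3N
Reagents that add atoms: none
Why: Swern oxidation stops at the aldehyde and the crude product is used at once so that the C9 centre, taken from the chiral pool, is not epimerised.

Step 8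
Reactants: 12 (S)-5-oxotetrahydrofuran-2-carbaldehyde
Product: 13 (S)-5-[(R)-1-hydroxyethyl]dihydrofuran-2(3H)-one
Conditions: MeTi(Oi-Pr)3, THF, −40 to 0 °C
Reagents that add atoms: methyltitanium triisopropoxide C[Ti](OC(C)C)(OC(C)C)OC(C)C
Why: Reetz-type methyltitanium addition is chemoselective for the aldehyde over the lactone and polar Felkin–Anh control by the ring oxygen should favour the (10R) carbinol; this centre is erased in step 23, so the minor epimer does no harm.

Step 9
Reactants: 13 (S)-5-[(R)-1-hydroxyethyl]dihydrofuran-2(3H)-one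
Product: 14 (S)-5-[(R)-1-(triethylsilyloxy)ethyl]dihydrofuran-2(3H)-one
Conditions: TESCl, imidazole, CH2Cl2, 0 °C
Reagents that add atoms: chlorotriethylsilane CC[Si](Cl)(CC)CC
Why: Silylation of the secondary alcohol; triethylsilyl is chosen because it can later be removed beside the two TBS ethers.

Step 10
Reactants: 14 (S)-5-[(R)-1-(triethylsilyloxy)ethyl]dihydrofuran-2(3H)-one
Product: 16 α-phosphono lactone (diethyl phosphonate at C7 of lactone 14; C7 epimers), via enol phosphate 15 (not isolated)
Conditions: LDA (1.1 equiv), THF, −78 °C; ClP(O)(OEt)2; then LDA (2.2 equiv), −78 °C to rt; AcOH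
Reagents that add atoms: diethyl chlorophosphate CCOP(=O)(Cl)OCC
Why: Wiemer phosphonate synthesis: O-phosphorylation of the lactone enolate gives 15, and a second deprotonation triggers the 1,3-phosphorus shift to the C-phosphonate at C7.

Step 11
Reactants: 16 α-phosphono lactone; 10 2-(4-methoxyphenyl)-1,3-dioxan-5-one
Product: 17 (S)-3-[2-(4-methoxyphenyl)-1,3-dioxan-5-ylidene]-5-[(R)-1-(triethylsilyloxy)ethyl]dihydrofuran-2(3H)-one (two acetal diastereomers, inconsequential)
Conditions: NaH, THF, 0 °C to rt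
Reagents that add atoms: none
Why: Horner–Wadsworth–Emmons olefination of the reactive, unhindered ketone builds the tetrasubstituted C7=C11 alkene, and since C11 carries two equivalent CH2O arms no alkene geometry has to be controlled.

Step 12
Reactants: 17 alkylidene lactone; 6 (S)-3-(tert-butyldimethylsilyloxy)-5-chloropent-1-yne
Product: 18 hydroxy enynone (C1–C10 chain: 1-Cl; (3S)-OTBS; C4≡C5; 6-oxo; 7-dioxanylidene; (9S)-OH; (10R)-OTES)
Conditions: 6, n-BuLi, THF, −78 °C; then 17, −78 to −40 °C; NH4Cl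
Reagents that add atoms: none
Why: A lithium acetylide adds once to a lactone because the tetrahedral lithium alkoxide survives at low temperature, so the C5–C6 bond and the ynone are formed while the ring oxygen is released as the C9 hydroxyl.

Step 13
Reactants: 18 hydroxy enynone
Product: 19 enynone with (9S)-OTBS
Conditions: TBSOTf, 2,6-lutidine, CH2Cl2, −78 °C
Reagents that add atoms: tert-butyldimethylsilyl triflate CC(C)(C)[Si](C)(C)OS(=O)(=O)C(F)(F)F
Why: Silyl triflate with a hindered base silylates the secondary C9 hydroxyl at low temperature without touching the ynone or the acetal.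

Step 14
Reactants: 19 enynone
Product: 20 (6R)-propargylic alcohol ((3S,6R,9S,10R); C4≡C5)
Conditions: (S)-Me-CBS (0.3 equiv), catecholborane, toluene, −78 °C
Reagents that add atoms: none
Why: Corey–Bakshi–Shibata reduction in which the linear alkynyl group acts as the small and the fully substituted alkenyl group as the large substituent, so that the (S)-catalyst is expected to give the (6R)-carbinol by reagent control.

Step 15
Reactants: 20 (6R)-propargylic alcohol
Product: 22 (Z)-4-iodo allylic alcohol ((3S,6R,9S,10R); iodine on C4 cis to C6), via cyclic alkenylalanate 21 (not isolated)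
Conditions: Red-Al, THF, 0 °C; EtOAc; then I2, THF, −78 °C
Reagents that add atoms: iodine II
Why: Hydroxyl-directed trans-hydroalumination of the propargylic alcohol (Corey method) delivers hydride to C5 and aluminium to C4 within the five-membered alanate 21, and iodinolysis with retention gives the (Z)-iodide with iodine cis to C6.

Step 16
Reactants: 22 (Z)-4-iodo allylic alcohol
Product: 23 (E)-allylic alcohol with C15 methyl on C4 ((3S,6R,9S,10R); C12/C13 oxygens in the PMP acetal)
Conditions: Me2CuLi (from MeLi and CuI), Et2O, 0 °C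
Reagents that add atoms: methyllithium (used as lithium dimethylcuprate) [Li]C
Why: Corey–Posner coupling of the alkenyl iodide with the Gilman reagent proceeds with retention, so the C15 methyl ends up cis to C6 and the C4=C5 alkene is E; the primary chloride reacts far more slowly.

Step 17
Reactants: 23 (E)-allylic alcohol
Product: 24 (3S,6R,9S,10R)-6,12-diol with C13–OPMB (C12 hydroxymethyl cis to C6)
Conditions: DIBAL-H (4 equiv), CH2Cl2, −78 to 0 °C; Rochelle salt
Reagents that add atoms: none
Why: Reductive opening of the p-methoxybenzylidene acetal by DIBAL-H, in which the aluminium alkoxide formed at C6 should coordinate the nearer acetal oxygen (on C12) so that this oxygen is freed and the PMB group stays on the C13 oxygen.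

Step 18
Reactants: 24 6,12-diol
Product: 25 dioxepine (C6/C12 acetonide; C13–OPMB; C3, C9–OTBS; C10–OTES; C1–Cl)
Conditions: 2-methoxypropene, PPTS (cat.), CH2Cl2, 0 °C
Reagents that add atoms: 2-methoxypropene COC(C)=C
Why: Acid-catalysed ketalisation of the cis-configured 2-ene-1,4-diol (C6 and C12 hydroxyls) with an enol ether gives the 4,7-dihydro-1,3-dioxepine under conditions mild enough for the doubly allylic C6–O bond.

Step 19
Reactants: 25 dioxepine
Product: 26 (10R)-alcohol (C10–OH free)
Conditions: HF·pyridine, pyridine, THF, 0 °C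
Reagents that add atoms: none
Why: Pyridine-buffered HF·pyridine cleaves a secondary triethylsilyl ether much faster than secondary TBS ethers and leaves the ketal and the PMB ether intact.

Step 20
Reactants: 26 (10R)-alcohol
Product: 27 (10S)-thioacetate
Conditions: PPh3, DIAD, AcSH, THF, 0 °C to rt
Reagents that add atoms: thioacetic acid CC(=O)S
Why: Mitsunobu thioesterification (Volante conditions) introduces sulfur at C10 with inversion under neutral conditions that leave the primary chloride untouched.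

Step 21
Reactants: 27 (10S)-thioacetate
Product: 29 eleven-membered cyclic sulfide (sulfur between C1 and C10), via thiol 28 (not isolated)
Conditions: K2CO3, NaI (cat.), MeOH/THF (degassed, 1 mM), 45 °C
Reagents that add atoms: none
Why: Methanolysis frees thiolate 28, which closes the eleven-membered ring by intramolecular SN2 displacement of the unhindered primary chloride at C1 under high dilution (thiolate macrocyclisation).

Step 22
Reactants: 29 eleven-membered cyclic sulfide
Product: 30 eleven-membered cyclic sulfone ((3S,6R,9S,10S); C6/C12 dioxepine; C13–OPMB; C3, C9–OTBS)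
Conditions: (NH4)6Mo7O24·4H2O (cat.), 30% H2O2, EtOH, 0 °C to rt
Reagents that add atoms: hydrogen peroxide OO
Why: Molybdate-catalysed hydrogen peroxide oxidises the sulfide through the sulfoxide to the sulfone and is known to be chemoselective for sulfur in the presence of unactivated alkenes.

Step 23
Reactants: 30 eleven-membered cyclic sulfone
Product: 33 ten-membered (1Z,4E)-diene bis-TBS ether fused to the dioxepine, via α-bromo sulfone 31 (not isolated), via episulfone 32 (not isolated)
Conditions: KOH/Al2O3, CBr2F2, t-BuOH/CH2Cl2, 0 °C to rt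
Reagents that add atoms: none
Why: Meyers–Chan variant of the Ramberg–Bäcklund reaction: KOH on alumina deprotonates an α-sulfonyl carbon (the C1 methylene is the more accessible), CBr2F2 brominates the carbanion to 31, the α′-carbanion at C10 displaces bromide in a 1,3-elimination to episulfone 32, and 32 loses SO2 in a cheletropic step to give C1=C10. The closest known reaction type is the Ramberg–Bäcklund contraction of medium and large cyclic sulfones to cycloalkenes, which also tolerates β-alkoxy sulfones. The ten-membered carbocycle is closed by ring contraction, not by macrocyclisation: the C1–C10 bond forms in the 3-exo-tet closure of the episulfone inside the eleven-membered ring and becomes the alkene when sulfur leaves. No stereocentre is created and the C10 centre is erased, so its configuration in 30 does not matter. The step needs the Z alkene and no β-elimination of the C9 silyl ether; the medium ring should only accommodate the cis-fused episulfone, which collapses stereospecifically to the Z alkene, and the supported base keeps the carbanion concentration low so that the intramolecular bromide displacement should outrun loss of silanolate. The ketal, the PMB ether and both TBS ethers are inert to hydroxide, which is why the butenolide is carried in reduced, masked form.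

Step 24
Reactants: 33 ten-membered diene bis-TBS ether
Product: 34 3,9-diol
Conditions: TBAF, THF, 0 °C to rt
Reagents that add atoms: none
Why: Fluoride cleaves both secondary TBS ethers; the ketal, the PMB ether and the diene are stable to TBAF.

Step 25
Reactants: 34 3,9-diol
Product: 35 3,9-diacetate
Conditions: Ac2O, pyridine, DMAP (cat.), CH2Cl2, rt
Reagents that add atoms: acetic anhydride CC(=O)OC(C)=O
Why: DMAP-catalysed acetylation of the two secondary alcohols installs the C3 and C9 acetates of the target.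

Step 26
Reactants: 35 3,9-diacetate
Product: 36 6,12-diol diacetate (C13–OPMB)
Conditions: PPTS (cat.), MeOH, rt
Reagents that add atoms: none
Why: Mild acid-catalysed transketalisation to methanol removes the seven-membered acetonide without ionising the doubly allylic C6–O bond or cleaving the acetates.

Step 27
Reactants: 36 6,12-diol diacetate
Product: 38 PMB-protected butenolide (C12 lactone carbonyl; lactone oxygen on C6), via lactol 37 (not isolated)
Conditions: TEMPO (cat.), PhI(OAc)2, CH2Cl2, rt
Reagents that add atoms: none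
Why: TEMPO/PhI(OAc)2 oxidises the primary allylic C12 alcohol in preference to the secondary C6 alcohol; the aldehyde is trapped as lactol 37, which is oxidised further to the butenolide (oxidative lactonisation of a 1,4-diol).

Step 28
Reactants: 38 PMB-protected butenolide
Product: 39 target CNP0328753.1
Conditions: DDQ, CH2Cl2/pH 7 buffer, 0 °C
Reagents that add atoms: none
Why: Oxidative cleavage of the p-methoxybenzyl ether by DDQ in wet dichloromethane frees the C13 hydroxyl without affecting the allylic acetates or the butenolide.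

Compound list

1 | 3-chloropropanoyl chloride | ClCCC(Cl)=O | starting material
2 | bis(trimethylsilyl)acetylene | C[Si](C)(C)C#C[Si](C)(C)C | starting material
3 | 5-chloro-1-(trimethylsilyl)pent-1-yn-3-one | C[Si](C)(C)C#CC(=O)CCCl | intermediate
4 | (S)-5-chloro-1-(trimethylsilyl)pent-1-yn-3-ol | C[Si](C)(C)C#C[C@@H](O)CCCl | intermediate
5 | (S)-3-(tert-butyldimethylsilyloxy)-5-chloro-1-(trimethylsilyl)pent-1-yne | C[Si](C)(C)C#C[C@@H](O[Si](C)(C)C(C)(C)C)CCCl | intermediate
6 | (S)-3-(tert-butyldimethylsilyloxy)-5-chloropent-1-yne | C#C[C@@H](O[Si](C)(C)C(C)(C)C)CCCl | intermediate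
7 | tris(hydroxymethyl)aminomethane hydrochloride | NC(CO)(CO)CO.Cl | starting material
8 | 4-methoxybenzaldehyde dimethyl acetal | COC(OC)c1ccc(OC)cc1 | starting material
9 | [5-amino-2-(4-methoxyphenyl)-1,3-dioxan-5-yl]methanol | NC1(CO)COC(OC1)c1ccc(OC)cc1 | intermediate
10 | 2-(4-methoxyphenyl)-1,3-dioxan-5-one | O=C1COC(OC1)c1ccc(OC)cc1 | intermediate
11 | (S)-5-(hydroxymethyl)dihydrofuran-2(3H)-one | OC[C@@H]1CCC(=O)O1 | starting material
12 | (S)-5-oxotetrahydrofuran-2-carbaldehyde | O=C[C@@H]1CCC(=O)O1 | intermediate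
13 | (S)-5-[(R)-1-hydroxyethyl]dihydrofuran-2(3H)-one | C[C@@H](O)[C@@H]1CCC(=O)O1 | intermediate
14 | (S)-5-[(R)-1-(triethylsilyloxy)ethyl]dihydrofuran-2(3H)-one | C[C@@H](O[Si](CC)(CC)CC)[C@@H]1CCC(=O)O1 | intermediate
15 | enol phosphate: diethyl (S)-5-[(R)-1-(triethylsilyloxy)ethyl]-4,5-dihydrofuran-2-yl phosphate | C[C@@H](O[Si](CC)(CC)CC)[C@@H]1CC=C(OP(=O)(OCC)OCC)O1 | intermediate
16 | α-phosphono lactone: diethyl {(5S)-2-oxo-5-[(R)-1-(triethylsilyloxy)ethyl]tetrahydrofuran-3-yl}phosphonate | C[C@@H](O[Si](CC)(CC)CC)[C@@H]1CC(P(=O)(OCC)OCC)C(=O)O1 | intermediate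
17 | (S)-3-[2-(4-methoxyphenyl)-1,3-dioxan-5-ylidene]-5-[(R)-1-(triethylsilyloxy)ethyl]dihydrofuran-2(3H)-one | C[C@@H](O[Si](CC)(CC)CC)[C@@H]1CC(=C2COC(OC2)c2ccc(OC)cc2)C(=O)O1 | intermediate
18 | hydroxy enynone; C1–C10 chain: 1-Cl, (3S)-OTBS, C4≡C5, 6-oxo, 7-[2-(4-methoxyphenyl)-1,3-dioxan-5-ylidene], (9S)-OH, (10R)-OTES | C[C@@H](O[Si](CC)(CC)CC)[C@@H](O)CC(=C1COC(OC1)c1ccc(OC)cc1)C(=O)C#C[C@@H](O[Si](C)(C)C(C)(C)C)CCCl | intermediate
19 | enynone as 18 with (9S)-OTBS | C[C@@H](O[Si](CC)(CC)CC)[C@@H](O[Si](C)(C)C(C)(C)C)CC(=C1COC(OC1)c1ccc(OC)cc1)C(=O)C#C[C@@H](O[Si](C)(C)C(C)(C)C)CCCl | intermediate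
20 | (3S,6R,9S,10R)-propargylic alcohol (6-OH, C4≡C5) | C[C@@H](O[Si](CC)(CC)CC)[C@@H](O[Si](C)(C)C(C)(C)C)CC(=C1COC(OC1)c1ccc(OC)cc1)[C@H](O)C#C[C@@H](O[Si](C)(C)C(C)(C)C)CCCl | intermediate
21 | cyclic alkenylalanate, sodium salt (Al on C4 and on the C6 oxygen) | [Na+].C[C@@H](O[Si](CC)(CC)CC)[C@@H](O[Si](C)(C)C(C)(C)C)CC(=C1COC(OC1)c1ccc(OC)cc1)[C@@H]1O[Al-](OCCOC)(OCCOC)C(=C1)[C@@H](O[Si](C)(C)C(C)(C)C)CCCl | intermediate
22 | (3S,6R,9S,10R)-(Z)-4-iodo allylic alcohol | C[C@@H](O[Si](CC)(CC)CC)[C@@H](O[Si](C)(C)C(C)(C)C)CC(=C1COC(OC1)c1ccc(OC)cc1)[C@H](O)/C=C(\I)[C@@H](O[Si](C)(C)C(C)(C)C)CCCl | intermediate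
23 | (3S,6R,9S,10R)-(4E)-allylic alcohol with C15 methyl, PMP acetal on the C12/C13 oxygens | C[C@@H](O[Si](CC)(CC)CC)[C@@H](O[Si](C)(C)C(C)(C)C)CC(=C1COC(OC1)c1ccc(OC)cc1)[C@H](O)/C=C(\C)[C@@H](O[Si](C)(C)C(C)(C)C)CCCl | intermediate
24 | (3S,6R,9S,10R)-6,12-diol, 13-PMB ether | C[C@@H](O[Si](CC)(CC)CC)[C@@H](O[Si](C)(C)C(C)(C)C)C/C(=C(\COCc1ccc(OC)cc1)CO)[C@H](O)/C=C(\C)[C@@H](O[Si](C)(C)C(C)(C)C)CCCl | intermediate
25 | dioxepine (C6/C12 acetonide), 10-OTES, 1-Cl | C[C@@H](O[Si](CC)(CC)CC)[C@@H](O[Si](C)(C)C(C)(C)C)CC1=C(COCc2ccc(OC)cc2)COC(C)(C)O[C@@H]1/C=C(\C)[C@@H](O[Si](C)(C)C(C)(C)C)CCCl | intermediate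
26 | dioxepine with free (10R)-OH | C[C@@H](O)[C@@H](O[Si](C)(C)C(C)(C)C)CC1=C(COCc2ccc(OC)cc2)COC(C)(C)O[C@@H]1/C=C(\C)[C@@H](O[Si](C)(C)C(C)(C)C)CCCl | intermediate
27 | (10S)-thioacetate | C[C@H](SC(C)=O)[C@@H](O[Si](C)(C)C(C)(C)C)CC1=C(COCc2ccc(OC)cc2)COC(C)(C)O[C@@H]1/C=C(\C)[C@@H](O[Si](C)(C)C(C)(C)C)CCCl | intermediate
28 | (10S)-thiol | C[C@H](S)[C@@H](O[Si](C)(C)C(C)(C)C)CC1=C(COCc2ccc(OC)cc2)COC(C)(C)O[C@@H]1/C=C(\C)[C@@H](O[Si](C)(C)C(C)(C)C)CCCl | intermediate
29 | eleven-membered cyclic sulfide (S between C1 and C10) | CC(C)(C)[Si](C)(C)O[C@H]1CC2=C(COCc3ccc(OC)cc3)COC(C)(C)O[C@@H]2/C=C(\C)[C@@H](O[Si](C)(C)C(C)(C)C)CCS[C@H]1C | intermediate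
30 | eleven-membered cyclic sulfone | CC(C)(C)[Si](C)(C)O[C@H]1CC2=C(COCc3ccc(OC)cc3)COC(C)(C)O[C@@H]2/C=C(\C)[C@@H](O[Si](C)(C)C(C)(C)C)CCS(=O)(=O)[C@H]1C | intermediate
31 | α-bromo sulfone (Br on C1) | CC(C)(C)[Si](C)(C)O[C@H]1CC2=C(COCc3ccc(OC)cc3)COC(C)(C)O[C@@H]2/C=C(\C)[C@@H](O[Si](C)(C)C(C)(C)C)CC(Br)S(=O)(=O)[C@H]1C | intermediate
32 | episulfone (thiirane 1,1-dioxide over C1 and C10) | CC(C)(C)[Si](C)(C)O[C@H]1CC2=C(COCc3ccc(OC)cc3)COC(C)(C)O[C@@H]2/C=C(\C)[C@@H](O[Si](C)(C)C(C)(C)C)CC3C1(C)S3(=O)=O | intermediate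
33 | ten-membered (1Z,4E)-diene bis-TBS ether fused to the dioxepine | CC(C)(C)[Si](C)(C)O[C@H]1CC2=C(COCc3ccc(OC)cc3)COC(C)(C)O[C@@H]2/C=C(\C)[C@@H](O[Si](C)(C)C(C)(C)C)C/C=C\1C | intermediate
34 | 3,9-diol | O[C@H]1CC2=C(COCc3ccc(OC)cc3)COC(C)(C)O[C@@H]2/C=C(\C)[C@@H](O)C/C=C\1C | intermediate
35 | 3,9-diacetate | CC(=O)O[C@H]1CC2=C(COCc3ccc(OC)cc3)COC(C)(C)O[C@@H]2/C=C(\C)[C@@H](OC(C)=O)C/C=C\1C | intermediate
36 | 6,12-diol 3,9-diacetate, 13-PMB ether | CC(=O)O[C@H]1C/C(=C(\COCc2ccc(OC)cc2)CO)[C@H](O)/C=C(\C)[C@@H](OC(C)=O)C/C=C\1C | intermediate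
37 | lactol | CC(=O)O[C@H]1CC2=C(COCc3ccc(OC)cc3)C(O)O[C@@H]2/C=C(\C)[C@@H](OC(C)=O)C/C=C\1C | intermediate
38 | PMB-protected butenolide | CC(=O)O[C@H]1CC2=C(COCc3ccc(OC)cc3)C(=O)O[C@@H]2/C=C(\C)[C@@H](OC(C)=O)C/C=C\1C | intermediate
39 | CNP0328753.1 (3S,6R,9S; 1Z,4E) | CC(=O)O[C@H]1CC2=C(CO)C(=O)O[C@@H]2/C=C(\C)[C@@H](OC(C)=O)C/C=C\1C | target

Total step count: 28. Longest linear sequence: 22 steps (steps 7–28, from 11). Side branches: steps 1–4 (alkyne 6) and steps 5–6 (ketone 10).

Steps most likely to fail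

Step 23 (key step). The C10 carbanion may expel the C9 silyloxy group instead of closing the episulfone, halogenation on the supported base may stall, or the alkene may form as an E/Z mixture. The fallback is the classical two-stage Ramberg–Bäcklund sequence, with the halogen installed before oxidation. It sets out from sulfide 29: N-chlorosuccinimide in CCl4 at 0 °C should chlorinate α to sulfur to give the α-chloro sulfide F1. Molybdate-catalysed H2O2 oxidation then gives the α-chloro sulfone F2. Brief treatment with KOt-Bu in THF at −78 °C effects the 1,3-elimination and loss of SO2 and comes back to the route at 33.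

Step 21. Closure of the medium ring may be outrun by intermolecular alkylation and oligomerisation because of transannular strain in the eleven-membered thiacycle. The fallback closes a larger ring through an S–S bond and then removes one sulfur. It sets out from 27: KSAc in DMF turns the C1 chloride into a second thioester, the bis(thioacetate) F3. Methanolysis with K2CO3 and oxidation with iodine under dilution should give the twelve-membered cyclic disulfide F4. Desulfurisation with P(NEt2)3 in hot benzene (Harpp sulfur extrusion) comes back to the route at 29.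

Step 17. The acetal opening may show poor regioselectivity and leave the PMB group on the C12 oxygen. The fallback differentiates the two arms by lactonisation instead. It sets out from 23: cold AcOH/THF/H2O hydrolyses the acetal to the triol F5. TEMPO/PhI(OAc)2 oxidises both primary alcohols, but only the arm cis to the C6 hydroxyl can lactonise, giving the 3-formyl butenolide F6. NaBH4/CeCl3 at −78 °C reduces the aldehyde to the 3-(hydroxymethyl) butenolide F7. PMB trichloroacetimidate with catalytic acid gives the PMB ether butenolide F8. DIBAL-H reduction of the lactone comes back to the route at 24.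

Further compounds

F1 | step 23 | α-chloro sulfide (Cl on C1 of 29) | CC(C)(C)[Si](C)(C)O[C@H]1CC2=C(COCc3ccc(OC)cc3)COC(C)(C)O[C@@H]2/C=C(\C)[C@@H](O[Si](C)(C)C(C)(C)C)CC(Cl)S[C@H]1C
F2 | step 23 | α-chloro sulfone | CC(C)(C)[Si](C)(C)O[C@H]1CC2=C(COCc3ccc(OC)cc3)COC(C)(C)O[C@@H]2/C=C(\C)[C@@H](O[Si](C)(C)C(C)(C)C)CC(Cl)S(=O)(=O)[C@H]1C
F3 | step 21 | bis(thioacetate) (SAc on C1 and C10) | C[C@H](SC(C)=O)[C@@H](O[Si](C)(C)C(C)(C)C)CC1=C(COCc2ccc(OC)cc2)COC(C)(C)O[C@@H]1/C=C(\C)[C@@H](O[Si](C)(C)C(C)(C)C)CCSC(C)=O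
F4 | step 21 | twelve-membered cyclic disulfide | CC(C)(C)[Si](C)(C)O[C@H]1CC2=C(COCc3ccc(OC)cc3)COC(C)(C)O[C@@H]2/C=C(\C)[C@@H](O[Si](C)(C)C(C)(C)C)CCSS[C@H]1C
F5 | step 17 | 6,12,13-triol | C[C@@H](O[Si](CC)(CC)CC)[C@@H](O[Si](C)(C)C(C)(C)C)CC(=C(CO)CO)[C@H](O)/C=C(\C)[C@@H](O[Si](C)(C)C(C)(C)C)CCCl
F6 | step 17 | 3-formyl butenolide (C13 aldehyde) | C[C@@H](O[Si](CC)(CC)CC)[C@@H](O[Si](C)(C)C(C)(C)C)CC1=C(C=O)C(=O)O[C@@H]1/C=C(\C)[C@@H](O[Si](C)(C)C(C)(C)C)CCCl
F7 | step 17 | 3-(hydroxymethyl) butenolide | C[C@@H](O[Si](CC)(CC)CC)[C@@H](O[Si](C)(C)C(C)(C)C)CC1=C(CO)C(=O)O[C@@H]1/C=C(\C)[C@@H](O[Si](C)(C)C(C)(C)C)CCCl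
F8 | step 17 | PMB ether butenolide | C[C@@H](O[Si](CC)(CC)CC)[C@@H](O[Si](C)(C)C(C)(C)C)CC1=C(COCc2ccc(OC)cc2)C(=O)O[C@@H]1/C=C(\C)[C@@H](O[Si](C)(C)C(C)(C)C)CCCl
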